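**Retrosynthetic overview**

1. The target comes from its 7,8-di-O-benzyl ether, this from the tetralin diester, and this from a 4-oxotetralin diester. C9 and C10 are carried as methyl esters and C4 as a ketone that is reduced away.
2. Ring B is closed last through C3–C4 by carbene-catalysed acyl-anion (Stetter) addition of a C4 aldehyde on C4a to C3 of a 2-(diarylmethyl)fumarate. The feature used is that C4 is an unsubstituted benzylic CH2 on C4a of ring A, para to O7, beside C3, whose carbon C10 can stand at the ester level.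
3. The fumarate comes from a 3,3-diarylpropanoate: C2–C3 by glyoxylate aldol and dehydration; C4 is placed on C4a by para-Claisen transfer of an O7 allyl group, isomerisation and cleavage.
4. C1 is set by rhodium/chiral-diene conjugate arylation of the ring A cinnamate (from 2,3-dihydroxy-4-methoxybenzaldehyde) with 3,4,5-trimethoxyphenylboronic acid. C2 is then fixed by protonation and C3 by enolisation of the β-keto ester in the key step; no late base equilibration of the diester is used, because there an isomer with an axial C2 ester would compete.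
5. Ring order: rings A and C are bought; ring B is the only ring formed (step 11).

Key step: step 11

Assumption (remark on the chemistry): locants C1–C8a of the 1-aryltetralin core are used for the corresponding atoms of all intermediates, and the enantiomer of the diene ligand in step 4 is the one that arylates the Re face of C1 (to be confirmed on the first run).

**Route**

Step 1
Reactants: 1 2,3-dihydroxy-4-methoxybenzaldehyde; 2 allyl bromide
Product: 3 3-(allyloxy)-2-hydroxy-4-methoxybenzaldehyde
Conditions: NaH (2.2 equiv), DMSO, 20 °C; then 2 (1.0 equiv); aq. HCl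
Reagents that add atoms: none
Why: Williamson etherification of the dianion, in which the O3 phenoxide (O7 of the target) is the more nucleophilic oxygen because the O2 phenoxide is delocalised into and chelated by the aldehyde, so mono-allylation should occur at O7.

Step 2
Reactants: 3 3-(allyloxy)-2-hydroxy-4-methoxybenzaldehyde; 4 benzyl bromide
Product: 5 3-(allyloxy)-2-(benzyloxy)-4-methoxybenzaldehyde
Conditions: K2CO3, DMF, 60 °C
Reagents that add atoms: none
Why: Williamson benzylation of the remaining hydrogen-bonded phenol (O8), which carbonate in DMF should drive to completion.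

Step 3
Reactants: 5 3-(allyloxy)-2-(benzyloxy)-4-methoxybenzaldehyde; 6 methyl (triphenylphosphoranylidene)acetate
Product: 7 methyl (E)-3-[3-(allyloxy)-2-(benzyloxy)-4-methoxyphenyl]prop-2-enoate
Conditions: toluene, 90 °C
Reagents that add atoms: none
Why: Wittig olefination with a stabilised ylide, which should give the (E)-cinnamate.

Step 4
Reactants: 7 methyl (E)-3-[3-(allyloxy)-2-(benzyloxy)-4-methoxyphenyl]prop-2-enoate; 8 3,4,5-trimethoxyphenylboronic acid
Product: 9 methyl (3S)-3-[3-(allyloxy)-2-(benzyloxy)-4-methoxyphenyl]-3-(3,4,5-trimethoxyphenyl)propanoate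
Conditions: Rh(acac)(C2H4)2 (3 mol %), enantiopure 2,5-diphenylbicyclo[2.2.2]octa-2,5-diene (Ph-bod*, 3.3 mol %), 8 (2.5 equiv), dioxane/H2O 10:1, 60 °C
Reagents that add atoms: none
Why: Hayashi–Miyaura rhodium-catalysed asymmetric conjugate arylation, in which the chiral diene selects the enoate face so that the aryl group adds to the Re face of C1 and sets (S)-C1, while the isolated allyl ether alkene is a far poorer acceptor than the enoate.

Step 5
Reactants: 9 methyl (3S)-3-[3-(allyloxy)-2-(benzyloxy)-4-methoxyphenyl]-3-(3,4,5-trimethoxyphenyl)propanoate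
Product: 10 methyl (3S)-3-[6-allyl-2-(benzyloxy)-3-hydroxy-4-methoxyphenyl]-3-(3,4,5-trimethoxyphenyl)propanoate
Conditions: N,N-diethylaniline, 200 °C, sealed tube
Reagents that add atoms: none
Why: aromatic para-Claisen rearrangement, a [3,3] shift of the O7 allyl group to a blocked ortho carbon (C6 or C8) followed by a Cope shift to C4a and tautomerisation; with both ortho positions oxygen-substituted the allyl group can end only at C4a, and C1 is not touched under neutral thermal conditions.

Step 6
Reactants: 10 methyl (3S)-3-[6-allyl-2-(benzyloxy)-3-hydroxy-4-methoxyphenyl]-3-(3,4,5-trimethoxyphenyl)propanoate; 4 benzyl bromide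
Product: 11 methyl (3S)-3-[6-allyl-2,3-bis(benzyloxy)-4-methoxyphenyl]-3-(3,4,5-trimethoxyphenyl)propanoate
Conditions: K2CO3, DMF, 50 °C
Reagents that add atoms: none
Why: Williamson benzylation of the free O7 phenol; carbonate does not enolise the ester.

Step 7
Reactants: 11 methyl (3S)-3-[6-allyl-2,3-bis(benzyloxy)-4-methoxyphenyl]-3-(3,4,5-trimethoxyphenyl)propanoate
Product: 12 methyl (3S)-3-{2,3-bis(benzyloxy)-4-methoxy-6-[(E)-prop-1-en-1-yl]phenyl}-3-(3,4,5-trimethoxyphenyl)propanoate
Conditions: RuHCl(CO)(PPh3)3 (5 mol %), toluene, 100 °C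
Reagents that add atoms: none
Why: ruthenium-hydride alkene isomerisation (hydrometalation and β-hydride elimination), which should move the double bond into conjugation with ring A as the (E)-propenyl group.

Step 8
Reactants: 12 methyl (3S)-3-{2,3-bis(benzyloxy)-4-methoxy-6-[(E)-prop-1-en-1-yl]phenyl}-3-(3,4,5-trimethoxyphenyl)propanoate; 13 methyl glyoxylate
Product: 14 dimethyl 2-[(S)-{2,3-bis(benzyloxy)-4-methoxy-6-[(E)-prop-1-en-1-yl]phenyl}(3,4,5-trimethoxyphenyl)methyl]-3-hydroxybutanedioate (C2/C3 diastereomer mixture)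
Conditions: LiN(iPr)2 (1.1 equiv), THF, −78 °C; then freshly cracked 13 (1.5 equiv), −78 °C; aq. NH4Cl
Reagents that add atoms: none
Why: aldol addition of the lithium ester enolate (C2) to the highly electrophilic glyoxylate, forming C2–C3; no stereocontrol is needed because both new centres are erased in step 9.

Step 9
Reactants: 14 dimethyl 2-[(S)-{2,3-bis(benzyloxy)-4-methoxy-6-[(E)-prop-1-en-1-yl]phenyl}(3,4,5-trimethoxyphenyl)methyl]-3-hydroxybutanedioate
Product: 16 dimethyl (E)-2-[(S)-{2,3-bis(benzyloxy)-4-methoxy-6-[(E)-prop-1-en-1-yl]phenyl}(3,4,5-trimethoxyphenyl)methyl]but-2-enedioate, via C3 mesylate 15 (not isolated)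
Conditions: MsCl (1.5 equiv), Et3N (4 equiv), CH2Cl2, 0 → 25 °C
Reagents that add atoms: methanesulfonyl chloride, CS(=O)(=O)Cl (its atoms stay only in 15)
Why: mesylation and E1cB elimination through the C2 ester enolate, which can place the double bond only at C2=C3 because the leaving group sits on C3; the (E)-diester with the ester groups trans is expected as the main isomer (any (Z)-isomer is removed by chromatography), and Et3N is used instead of an amidine base to spare the doubly benzylic C1–H.

Step 10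
Reactants: 16 dimethyl (E)-2-[(S)-{2,3-bis(benzyloxy)-4-methoxy-6-[(E)-prop-1-en-1-yl]phenyl}(3,4,5-trimethoxyphenyl)methyl]but-2-enedioate
Product: 18 dimethyl (E)-2-[(S)-[2,3-bis(benzyloxy)-6-formyl-4-methoxyphenyl](3,4,5-trimethoxyphenyl)methyl]but-2-enedioate, via vicinal diol 17 (not isolated)
Conditions: K2OsO4·2H2O (2 mol %), NaIO4 (4 equiv), 2,6-lutidine (2 equiv), dioxane/H2O 3:1, 20 °C
Reagents that add atoms: sodium periodate, [Na+].[O-]I(=O)(=O)=O (oxygen passed on through the osmium catalyst)
Why: Lemieux–Johnson oxidative cleavage, in which the electrophilic osmium oxidant should select the electron-rich styrenyl alkene over the electron-poor trisubstituted fumarate.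

Step 11
Reactants: 18 dimethyl (E)-2-[(S)-[2,3-bis(benzyloxy)-6-formyl-4-methoxyphenyl](3,4,5-trimethoxyphenyl)methyl]but-2-enedioate
Product: 19 dimethyl (1S,2S,3R)-7,8-bis(benzyloxy)-6-methoxy-4-oxo-1-(3,4,5-trimethoxyphenyl)-1,2,3,4-tetrahydronaphthalene-2,3-dicarboxylate
Conditions: 2-(pentafluorophenyl)-6,7-dihydro-5H-pyrrolo[2,1-c][1,2,4]triazol-2-ium tetrafluoroborate (20 mol %), KN(SiMe3)2 (18 mol %), toluene, 25 °C
Reagents that add atoms: none
Why: Proposed new method: the carbene adds to the C4 aldehyde, proton transfer gives the Breslow enaminol, its acyl-anion carbon C4 adds to C3 of the fumarate (β to the C2 ester), and protonation of the C2 ester enolate with loss of the carbene gives the 4-oxotetralin; the closest known reactions are the intramolecular Stetter cyclisation of aryl aldehydes onto tethered enoates by exo closure and the intermolecular Stetter addition to dialkyl fumarates. Ring B closes in the 6-endo-trig mode, which should be preferred over 5-exo attack at C2 because C2 is fully substituted and flanked by the diarylmethine, whereas C3 carries only H and an ester. C1 controls the face: peri strain with the C8 benzyloxy group and 1,2-strain with the C2 ester hold the C1 aryl pseudoaxial on the side away from the incoming C4, so C2 should be protonated from the open face and its ester end up cis to the aryl. C3, α to both ketone and ester, should equilibrate through the enol to the equatorial position, trans to the C2 ester and away from the pseudoaxial aryl. The step needs chemoselectivity against base-induced migration of the C2=C3 bond toward C1, which is addressed by using less base than triazolium salt so that no base stronger than the carbene is present.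

Step 12
Reactants: 19 dimethyl (1S,2S,3R)-7,8-bis(benzyloxy)-6-methoxy-4-oxo-1-(3,4,5-trimethoxyphenyl)-1,2,3,4-tetrahydronaphthalene-2,3-dicarboxylate
Product: 20 dimethyl (1S,2S,3R)-7,8-bis(benzyloxy)-4-hydroxy-6-methoxy-1-(3,4,5-trimethoxyphenyl)-1,2,3,4-tetrahydronaphthalene-2,3-dicarboxylate (both C4 epimers)
Conditions: NaBH4, MeOH/THF, −20 → 0 °C
Reagents that add atoms: none
Why: borohydride reduction of the aryl ketone of the β-keto ester, which should leave both esters and the C2 centre untouched at low temperature; the C4 configuration is irrelevant.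

Step 13
Reactants: 20 dimethyl (1S,2S,3R)-7,8-bis(benzyloxy)-4-hydroxy-6-methoxy-1-(3,4,5-trimethoxyphenyl)-1,2,3,4-tetrahydronaphthalene-2,3-dicarboxylate
Product: 21 dimethyl (1S,2S,3S)-7,8-bis(benzyloxy)-6-methoxy-1-(3,4,5-trimethoxyphenyl)-1,2,3,4-tetrahydronaphthalene-2,3-dicarboxylate
Conditions: Et3SiH (5 equiv), CF3CO2H (10 equiv), CH2Cl2, 0 °C
Reagents that add atoms: none
Why: ionic hydrogenation, in which acid ionises the C4 alcohol to a benzylic cation stabilised by the para O7 ether and the silane should reduce it before H3 is lost; C2 and C3 are not enolised under acid (the C3 descriptor changes only because C4 drops in priority).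

Step 14
Reactants: 21 dimethyl (1S,2S,3S)-7,8-bis(benzyloxy)-6-methoxy-1-(3,4,5-trimethoxyphenyl)-1,2,3,4-tetrahydronaphthalene-2,3-dicarboxylate
Product: 22 [(1S,2S,3S)-7,8-bis(benzyloxy)-6-methoxy-1-(3,4,5-trimethoxyphenyl)-1,2,3,4-tetrahydronaphthalene-2,3-diyl]dimethanol
Conditions: LiAlH4, THF, 0 °C; Fieser work-up
Reagents that add atoms: none
Why: hydride reduction of both esters to the primary alcohols C9H2OH and C10H2OH, which should be faster than enolisation at 0 °C, so C2 and C3 are retained.

Step 15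
Reactants: 22 [(1S,2S,3S)-7,8-bis(benzyloxy)-6-methoxy-1-(3,4,5-trimethoxyphenyl)-1,2,3,4-tetrahydronaphthalene-2,3-diyl]dimethanol
Product: 23 [(1S,2S,3S)-7,8-dihydroxy-6-methoxy-1-(3,4,5-trimethoxyphenyl)-1,2,3,4-tetrahydronaphthalene-2,3-diyl]dimethanol (CNP0188980.2)
Conditions: H2 (1 atm), Pd/C (10 %), MeOH/EtOAc, 25 °C, argon-flushed work-up
Reagents that add atoms: none
Why: catalytic hydrogenolysis of the two benzyl aryl ethers, which should free the catechol without touching the diarylmethine or the primary alcohols.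

**Compound list**

1 | 2,3-dihydroxy-4-methoxybenzaldehyde | COc1ccc(C=O)c(O)c1O | starting material
2 | allyl bromide | C=CCBr | starting material
3 | 3-(allyloxy)-2-hydroxy-4-methoxybenzaldehyde | COc1ccc(C=O)c(O)c1OCC=C | intermediate
4 | benzyl bromide | BrCc1ccccc1 | starting material
5 | 3-(allyloxy)-2-(benzyloxy)-4-methoxybenzaldehyde | COc1ccc(C=O)c(OCc2ccccc2)c1OCC=C | intermediate
6 | methyl (triphenylphosphoranylidene)acetate | COC(=O)C=P(c1ccccc1)(c1ccccc1)c1ccccc1 | starting material
7 | methyl (E)-3-[3-(allyloxy)-2-(benzyloxy)-4-methoxyphenyl]prop-2-enoate | COC(=O)/C=C/c1ccc(OC)c(OCC=C)c1OCc1ccccc1 | intermediate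
8 | 3,4,5-trimethoxyphenylboronic acid | COc1cc(B(O)O)cc(OC)c1OC | starting material
9 | methyl (3S)-3-[3-(allyloxy)-2-(benzyloxy)-4-methoxyphenyl]-3-(3,4,5-trimethoxyphenyl)propanoate | COc1ccc(c(OCc2ccccc2)c1OCC=C)[C@H](c3cc(OC)c(OC)c(OC)c3)CC(=O)OC | intermediate
10 | methyl (3S)-3-[6-allyl-2-(benzyloxy)-3-hydroxy-4-methoxyphenyl]-3-(3,4,5-trimethoxyphenyl)propanoate | COc1cc(CC=C)c(c(OCc2ccccc2)c1O)[C@H](c3cc(OC)c(OC)c(OC)c3)CC(=O)OC | intermediate
11 | methyl (3S)-3-[6-allyl-2,3-bis(benzyloxy)-4-methoxyphenyl]-3-(3,4,5-trimethoxyphenyl)propanoate | COc1cc(CC=C)c(c(OCc2ccccc2)c1OCc3ccccc3)[C@H](c4cc(OC)c(OC)c(OC)c4)CC(=O)OC | intermediate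
12 | methyl (3S)-3-{2,3-bis(benzyloxy)-4-methoxy-6-[(E)-prop-1-en-1-yl]phenyl}-3-(3,4,5-trimethoxyphenyl)propanoate | COc1cc(/C=C/C)c(c(OCc2ccccc2)c1OCc3ccccc3)[C@H](c4cc(OC)c(OC)c(OC)c4)CC(=O)OC | intermediate
13 | methyl glyoxylate | COC(=O)C=O | starting material
14 | dimethyl 2-[(S)-{2,3-bis(benzyloxy)-4-methoxy-6-[(E)-prop-1-en-1-yl]phenyl}(3,4,5-trimethoxyphenyl)methyl]-3-hydroxybutanedioate (C2/C3 diastereomer mixture) | COc1cc(/C=C/C)c(c(OCc2ccccc2)c1OCc3ccccc3)[C@H](c4cc(OC)c(OC)c(OC)c4)C(C(=O)OC)C(O)C(=O)OC | intermediate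
15 | C3 methanesulfonate of 14 (not isolated) | COc1cc(/C=C/C)c(c(OCc2ccccc2)c1OCc3ccccc3)[C@H](c4cc(OC)c(OC)c(OC)c4)C(C(=O)OC)C(OS(C)(=O)=O)C(=O)OC | intermediate
16 | dimethyl (E)-2-[(S)-{2,3-bis(benzyloxy)-4-methoxy-6-[(E)-prop-1-en-1-yl]phenyl}(3,4,5-trimethoxyphenyl)methyl]but-2-enedioate | COc1cc(/C=C/C)c(c(OCc2ccccc2)c1OCc3ccccc3)[C@H](c4cc(OC)c(OC)c(OC)c4)/C(C(=O)OC)=C\C(=O)OC | intermediate
17 | vicinal diol from dihydroxylation of the propenyl group of 16 (not isolated; diol carbons unspecified) | COc1cc(C(O)C(C)O)c(c(OCc2ccccc2)c1OCc3ccccc3)[C@H](c4cc(OC)c(OC)c(OC)c4)/C(C(=O)OC)=C\C(=O)OC | intermediate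
18 | dimethyl (E)-2-[(S)-[2,3-bis(benzyloxy)-6-formyl-4-methoxyphenyl](3,4,5-trimethoxyphenyl)methyl]but-2-enedioate (key-step precursor) | COc1cc(C=O)c(c(OCc2ccccc2)c1OCc3ccccc3)[C@H](c4cc(OC)c(OC)c(OC)c4)/C(C(=O)OC)=C\C(=O)OC | intermediate
19 | dimethyl (1S,2S,3R)-7,8-bis(benzyloxy)-6-methoxy-4-oxo-1-(3,4,5-trimethoxyphenyl)-1,2,3,4-tetrahydronaphthalene-2,3-dicarboxylate (key-step product) | COc1cc2c(c(OCc3ccccc3)c1OCc4ccccc4)[C@H](c5cc(OC)c(OC)c(OC)c5)[C@H](C(=O)OC)[C@@H](C(=O)OC)C2=O | intermediate
20 | dimethyl (1S,2S,3R)-7,8-bis(benzyloxy)-4-hydroxy-6-methoxy-1-(3,4,5-trimethoxyphenyl)-1,2,3,4-tetrahydronaphthalene-2,3-dicarboxylate (both C4 epimers) | COc1cc2c(c(OCc3ccccc3)c1OCc4ccccc4)[C@H](c5cc(OC)c(OC)c(OC)c5)[C@H](C(=O)OC)[C@@H](C(=O)OC)C2O | intermediate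
21 | dimethyl (1S,2S,3S)-7,8-bis(benzyloxy)-6-methoxy-1-(3,4,5-trimethoxyphenyl)-1,2,3,4-tetrahydronaphthalene-2,3-dicarboxylate | COc1cc2c(c(OCc3ccccc3)c1OCc4ccccc4)[C@H](c5cc(OC)c(OC)c(OC)c5)[C@H](C(=O)OC)[C@@H](C(=O)OC)C2 | intermediate
22 | [(1S,2S,3S)-7,8-bis(benzyloxy)-6-methoxy-1-(3,4,5-trimethoxyphenyl)-1,2,3,4-tetrahydronaphthalene-2,3-diyl]dimethanol | COc1cc2c(c(OCc3ccccc3)c1OCc4ccccc4)[C@H](c5cc(OC)c(OC)c(OC)c5)[C@H](CO)[C@@H](CO)C2 | intermediate
23 | [(1S,2S,3S)-7,8-dihydroxy-6-methoxy-1-(3,4,5-trimethoxyphenyl)-1,2,3,4-tetrahydronaphthalene-2,3-diyl]dimethanol (CNP0188980.2) | COc1cc2c(c(O)c1O)[C@H](c1cc(OC)c(OC)c(OC)c1)[C@H](CO)[C@@H](CO)C2 | target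

**Step count and risks**

Total step count: 15. Longest linear sequence: 15 steps (from 1).

Steps most likely to fail:

Step 11 (carries the proposed new method). The endo closure may be slow, so that the aldehyde is consumed by benzoin-type pathways. The acyl anion may attack C2 in the 5-exo mode. The carbene may act as a base and move the C2=C3 bond toward C1, which destroys both the acceptor and the C1 centre. C2 may be protonated from the wrong face. The fallback is a Dieckmann condensation, which sets out from 12 and comes back at 19. The lithium enolate of 12 (LiN(iPr)2, THF, −78 °C) is alkylated with methyl bromoacetate to give dimethyl 2-[(S)-{2,3-bis(benzyloxy)-4-methoxy-6-[(E)-prop-1-en-1-yl]phenyl}(3,4,5-trimethoxyphenyl)methyl]butanedioate F1. Cleavage with K2OsO4·2H2O/NaIO4 gives the corresponding 6-formyl succinate F2. Pinnick oxidation (NaClO2, NaH2PO4, 2-methyl-2-butene) gives the benzoic acid F3, and trimethylsilyldiazomethane gives the methyl benzoate triester F4. LiN(SiMe3)2 (3 equiv, THF, −78 → 0 °C) should then condense the C3 enolate onto the aryl ester to form the six-membered β-keto ester; the five-membered alternative from the C2 enolate cannot form a stabilised enolate and reverts. Quenching the resulting C2,C3-dienolate with acetic acid at −78 °C should protonate C2 on the face away from the pseudoaxial aryl, and C3 settles as in the main route, giving 19.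

Step 9. The amine base may remove the doubly benzylic C1–H of the product, so that the double bond migrates into conjugation with the aryl rings and the C1 centre is lost; the elimination may also stall at the mesylate or give mainly the wrong alkene geometry. The fallback is an oxidative dehydrogenation without base, which sets out from 12 and comes back at 16. Compound 12 is alkylated as above to the succinate F1. Deprotonation at the less hindered C3 (LiN(iPr)2, THF, −78 °C) and trapping with PhSeBr gives dimethyl 2-[(S)-{2,3-bis(benzyloxy)-4-methoxy-6-[(E)-prop-1-en-1-yl]phenyl}(3,4,5-trimethoxyphenyl)methyl]-3-(phenylselanyl)butanedioate F5. Oxidation with H2O2 (pyridine, CH2Cl2, 0 → 25 °C) triggers selenoxide syn-elimination toward the only β-hydrogen (C2–H) and should give 16 under neutral conditions.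

Step 5. At 200 °C the allyl transfer may be incomplete, may be diverted by loss of an ortho alkoxy group from the dienone intermediate, or may be accompanied by thermal cleavage of the O8 benzyl ether. The fallback is halogenation and cross-coupling, which sets out from 9 and comes back at 12. The allyl ether is removed with Pd(PPh3)4 and morpholine (THF, 25 °C) to give methyl (3S)-3-[2-(benzyloxy)-3-hydroxy-4-methoxyphenyl]-3-(3,4,5-trimethoxyphenyl)propanoate F6. N-Bromosuccinimide (CH2Cl2, −40 °C) should brominate the free phenol at its only open activated position, para to O7 (C4a), much faster than it attacks the aryl ethers, giving methyl (3S)-3-[2-(benzyloxy)-6-bromo-3-hydroxy-4-methoxyphenyl]-3-(3,4,5-trimethoxyphenyl)propanoate F7. Benzylation (benzyl bromide, K2CO3, DMF) gives methyl (3S)-3-[2,3-bis(benzyloxy)-6-bromo-4-methoxyphenyl]-3-(3,4,5-trimethoxyphenyl)propanoate F8. Suzuki–Miyaura coupling with (E)-prop-1-enylboronic acid pinacol ester (PdCl2(dppf), K3PO4, dioxane/H2O, 80 °C) should give 12.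

**Further compounds**

F1 | step 11 | dimethyl 2-[(S)-{2,3-bis(benzyloxy)-4-methoxy-6-[(E)-prop-1-en-1-yl]phenyl}(3,4,5-trimethoxyphenyl)methyl]butanedioate (C2 epimers) | COc1cc(/C=C/C)c(c(OCc2ccccc2)c1OCc3ccccc3)[C@H](c4cc(OC)c(OC)c(OC)c4)C(C(=O)OC)CC(=O)OC
F2 | step 11 | dimethyl 2-[(S)-[2,3-bis(benzyloxy)-6-formyl-4-methoxyphenyl](3,4,5-trimethoxyphenyl)methyl]butanedioate | COc1cc(C=O)c(c(OCc2ccccc2)c1OCc3ccccc3)[C@H](c4cc(OC)c(OC)c(OC)c4)C(C(=O)OC)CC(=O)OC
F3 | step 11 | 3,4-bis(benzyloxy)-2-[(1S)-3-methoxy-2-(methoxycarbonyl)-3-oxo... i.e. the benzoic acid from F2 (CHO oxidised to CO2H) | COc1cc(C(=O)O)c(c(OCc2ccccc2)c1OCc3ccccc3)[C@H](c4cc(OC)c(OC)c(OC)c4)C(C(=O)OC)CC(=O)OC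
F4 | step 11 | methyl ester of F3 (aryl CO2Me triester) | COc1cc(C(=O)OC)c(c(OCc2ccccc2)c1OCc3ccccc3)[C@H](c4cc(OC)c(OC)c(OC)c4)C(C(=O)OC)CC(=O)OC
F5 | step 9 | dimethyl 2-[(S)-{2,3-bis(benzyloxy)-4-methoxy-6-[(E)-prop-1-en-1-yl]phenyl}(3,4,5-trimethoxyphenyl)methyl]-3-(phenylselanyl)butanedioate | COc1cc(/C=C/C)c(c(OCc2ccccc2)c1OCc3ccccc3)[C@H](c4cc(OC)c(OC)c(OC)c4)C(C(=O)OC)C([Se]c5ccccc5)C(=O)OC
F6 | step 5 | methyl (3S)-3-[2-(benzyloxy)-3-hydroxy-4-methoxyphenyl]-3-(3,4,5-trimethoxyphenyl)propanoate | COc1ccc(c(OCc2ccccc2)c1O)[C@H](c3cc(OC)c(OC)c(OC)c3)CC(=O)OC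
F7 | step 5 | methyl (3S)-3-[2-(benzyloxy)-6-bromo-3-hydroxy-4-methoxyphenyl]-3-(3,4,5-trimethoxyphenyl)propanoate | COc1cc(Br)c(c(OCc2ccccc2)c1O)[C@H](c3cc(OC)c(OC)c(OC)c3)CC(=O)OC
F8 | step 5 | methyl (3S)-3-[2,3-bis(benzyloxy)-6-bromo-4-methoxyphenyl]-3-(3,4,5-trimethoxyphenyl)propanoate | COc1cc(Br)c(c(OCc2ccccc2)c1OCc3ccccc3)[C@H](c4cc(OC)c(OC)c(OC)c4)CC(=O)OC
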